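**Retrosynthetic overview**

1. The strategy rests on chromone ring A (C4a, C5, C6, C7, C8, C8a): a benzene ring with OH on C5 and OMe on C7, meta to each other, sharing the C4a=C8a bond with the pyranone. After removal of three MOM ethers, ring A is disconnected at C4a–C5, C5–C6 and C7–C8 into a 2-diazoacetyl-5-aryl-4-pyranone and methoxyacetylene.
2. The diazo ketone comes from the pyranone-2-carboxylic acid. The pyranone (later ring C) is bought as comenic acid and joined to ring B by Suzuki coupling of its 5-triflate with a ring B pinacol boronate.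
3. The boronate comes from the ring B bromide carrying the (E)-1,3,3-triarylpropene chain. That chain arises by reduction and dehydration of a β,β-diaryl ketone, itself made by rhodium-catalysed asymmetric arylation of a ring B/ring D chalcone with the ring E boronic acid, which sets C*.
4. Ring order: rings B, D and E are bought as benzenes and ring C as the pyranone; ring A is the only ring formed, in the last skeletal step.

Key step: step 14

**Remarks**

- Ar* stands for the 5-[(1S,2E)-1-(2,4-dimethoxyphenyl)-3-[4-(methoxymethoxy)phenyl]prop-2-en-1-yl]-2,4-bis(methoxymethoxy)phenyl group (ring B with its side chain, bonded through ring B C1).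
- Assumption: comenic acid is taken as a catalogue compound (it is the oxidation product of kojic acid). Methoxyacetylene boils near room temperature and is therefore made fresh in step 13.
- The (R)-antipode of BINAP in step 4 is assigned from the usual facial model for enone insertion (aryl delivered to the re face of Cβ). The sense should be confirmed on the first batch and the ligand antipode exchanged if needed.
- C* has the descriptor S in all MOM-protected compounds and R in the target. The change in step 15 comes only from the CIP ranking of rings B and E; no bond at C* is touched.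

**Route**

Step 1
Reactants: 1 5-bromo-2,4-dihydroxybenzaldehyde
Product: 2 5-bromo-2,4-bis(methoxymethoxy)benzaldehyde
Conditions: NaH (2.4 equiv), MOMCl (2.6 equiv), DMF, 0 °C to rt
Reagents that add atoms: chloromethyl methyl ether (MOMCl), COCCl
Why: Williamson-type O-alkylation of both phenoxides (NaH also frees the hydrogen-bonded 2-hydroxyl) should give the bis-MOM ether, which tolerates the basic, reductive and palladium steps ahead.

Step 2
Reactants: 3 4'-hydroxyacetophenone
Product: 4 4'-(methoxymethoxy)acetophenone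
Conditions: MOMCl (1.3 equiv), K2CO3 (2 equiv), acetone, reflux
Reagents that add atoms: chloromethyl methyl ether (MOMCl), COCCl
Why: O-alkylation of the phenoxide (MOM protection) masks the ring D phenol before the aldol step.

Step 3
Reactants: 2 5-bromo-2,4-bis(methoxymethoxy)benzaldehyde, 4 4'-(methoxymethoxy)acetophenone
Product: 5 (2E)-3-[5-bromo-2,4-bis(methoxymethoxy)phenyl]-1-[4-(methoxymethoxy)phenyl]prop-2-en-1-one
Conditions: KOH (aq. 50 %), EtOH, rt
Reagents that add atoms: none
Why: Claisen–Schmidt condensation of a non-enolisable aldehyde with an aryl methyl ketone should give the conjugated E-chalcone under thermodynamic control.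

Step 4
Reactants: 5 the bromochalcone, 6 2,4-dimethoxyphenylboronic acid
Product: 7 (3S)-3-[5-bromo-2,4-bis(methoxymethoxy)phenyl]-3-(2,4-dimethoxyphenyl)-1-[4-(methoxymethoxy)phenyl]propan-1-one
Conditions: Rh(acac)(C2H4)2 (5 mol %), (R)-BINAP (6 mol %), 6 (4 equiv), 1,4-dioxane/H2O 10:1, 100 °C
Reagents that add atoms: none
Why: Hayashi–Miyaura asymmetric 1,4-addition, in which the aryl–rhodium species bearing (R)-BINAP should insert the enone through the re face of Cβ and so set C* with ring E, H, CH2 and ring B arranged as in the target, the aryl bromide being inert to monovalent rhodium.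

Step 5
Reactants: 7 the β,β-diaryl ketone
Product: 8 (3S)-3-[5-bromo-2,4-bis(methoxymethoxy)phenyl]-3-(2,4-dimethoxyphenyl)-1-[4-(methoxymethoxy)phenyl]propan-1-ol (both C1 epimers)
Conditions: NaBH4, MeOH/THF 1:1, 0 °C
Reagents that add atoms: none
Why: Borohydride 1,2-reduction of the aryl ketone; the carbinol centre forms without control and disappears in step 6, while C* is not enolisable and stays fixed.

Step 6
Reactants: 8 the benzylic alcohol
Product: 9 1-bromo-5-[(1S,2E)-1-(2,4-dimethoxyphenyl)-3-[4-(methoxymethoxy)phenyl]prop-2-en-1-yl]-2,4-bis(methoxymethoxy)benzene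
Conditions: methyl N-(triethylammoniosulfonyl)carbamate (Burgess reagent, 2 equiv), PhMe, 60 °C
Reagents that add atoms: none
Why: Burgess dehydration (syn-elimination of the benzylic sulfamate) is neutral and spares the MOM ethers, should favour the E-styrene conjugated with ring D, and leaves C* uninvolved.

Step 7
Reactants: 9 the aryl bromide
Product: 10 2-Ar*-4,4,5,5-tetramethyl-1,3,2-dioxaborolane (Ar*–Bpin)
Conditions: B2pin2 (1.5 equiv), PdCl2(dppf)·CH2Cl2 (5 mol %), KOAc (3 equiv), 1,4-dioxane, 90 °C
Reagents that add atoms: bis(pinacolato)diboron, CC1(C)OB(B2OC(C)(C)C(C)(C)O2)OC1(C)C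
Why: Miyaura borylation via oxidative addition of zerovalent palladium into the C–Br bond and acetate-assisted transmetalation; the disubstituted alkene and the MOM ethers are spectators.

Step 8
Reactants: 11 comenic acid (5-hydroxy-4-oxo-4H-pyran-2-carboxylic acid)
Product: 12 methyl 5-hydroxy-4-oxo-4H-pyran-2-carboxylate (methyl comenate)
Conditions: MeOH, H2SO4 (cat.), reflux
Reagents that add atoms: methanol, CO
Why: Fischer esterification of the carboxylic acid; the enolic 5-hydroxyl does not react.

Step 9
Reactants: 12 methyl comenate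
Product: 13 methyl 4-oxo-5-[(trifluoromethanesulfonyl)oxy]-4H-pyran-2-carboxylate
Conditions: Tf2O (1.1 equiv), pyridine (2 equiv), CH2Cl2, −20 to 0 °C
Reagents that add atoms: trifluoromethanesulfonic anhydride, O=S(=O)(OS(=O)(=O)C(F)(F)F)C(F)(F)F
Why: O-Sulfonylation of the only hydroxyl gives an electron-poor enol triflate, the type of 3-triflyloxy-4-pyranone that is an established cross-coupling partner.

Step 10
Reactants: 10 Ar*–Bpin, 13 the pyranone triflate
Product: 14 methyl 5-Ar*-4-oxo-4H-pyran-2-carboxylate
Conditions: Pd(OAc)2 (5 mol %), SPhos (10 mol %), K3PO4 (2 equiv), PhMe/H2O 20:1, 70 °C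
Reagents that add atoms: none
Why: Suzuki–Miyaura coupling, in which oxidative addition to the pyranone C–OTf bond is fast and the mild phosphate base in nearly anhydrous toluene should spare the ester and the pyranone ring.

Step 11
Reactants: 14 the methyl ester
Product: 15 5-Ar*-4-oxo-4H-pyran-2-carboxylic acid
Conditions: LiOH·H2O (1.3 equiv), THF/H2O 3:1, 0 °C; then 0.5 M aq. HCl to pH 3–4, 0 °C
Reagents that add atoms: lithium hydroxide monohydrate, [Li+].[OH-].O
Why: Saponification of an activated heteroaryl ester should outrun hydroxide attack on the pyranone at 0 °C, and the MOM ethers survive the brief cold acidification.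

Step 12
Reactants: 15 the carboxylic acid
Product: 17 2-(diazoacetyl)-5-Ar*-4H-pyran-4-one, via acid chloride 16 (not isolated)
Conditions: (i) 1-chloro-N,N,2-trimethylprop-1-en-1-amine (1.2 equiv), CH2Cl2, 0 °C to rt; (ii) added to CH2N2 (4 equiv), Et2O, −10 to 0 °C
Reagents that add atoms: diazomethane, C=[N+]=[N-]
Why: Neutral acid chloride formation with the α-chloroenamine followed by Arndt–Eistert-type acylation of diazomethane (a second equivalent takes up HCl), with inverse addition at low temperature to keep acylation ahead of dipolar cycloaddition to the pyranone.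

Step 13
Reactants: 18 2-chloro-1,1-dimethoxyethane (chloroacetaldehyde dimethyl acetal)
Product: 20 methoxyacetylene, via sodium methoxyacetylide 19 (not isolated)
Conditions: NaNH2 (3.1 equiv), liq. NH3, −33 °C; then cold sat. aq. NaCl, −70 °C to rt, distilled into a −78 °C trap; stored as a solution in ClCH2CH2Cl at −20 °C
Reagents that add atoms: none
Why: Double base-induced elimination (HCl, then methanol) from the chloroacetal is the standard preparation of 1-alkoxyalkynes, and aqueous quench protonates the acetylide.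

Step 14
Reactants: 17 2-(diazoacetyl)-5-Ar*-4H-pyran-4-one, 20 methoxyacetylene
Product: 25 5-hydroxy-7-methoxy-3-Ar*-4H-chromen-4-one, via pyranonylketene 21 (not isolated), via methoxycyclobutenone 22 (not isolated), via dienylketene 23 (not isolated), via dienone tautomer 24 (not isolated)
Conditions: 20 (5 equiv), ClCH2CH2Cl (0.02 M), hν (LED, 405–450 nm), 10 °C, sealed Pyrex tube; then excess 20 evaporated, PhMe, 90 °C
Reagents that add atoms: none
Why: Proposed new method: excitation of the diazo ketone should expel N2 with migration of the pyranonyl group (Wolff rearrangement) to ketene 21, whose C=C adds methoxyacetylene in a [2+2] cycloaddition to cyclobutenone 22; reversible four-electron electrocyclic opening gives dienylketene 23, the rotamer with the pyranonyl group cis to the ketene carbon closes by thermal six-electron electrocyclisation onto pyranone C3, and enolisation of β-diketone 24 aromatises ring A. The closest known reaction type is the Danheiser benzannulation in its photo-Wolff form, established for α,β-unsaturated and aryl or heteroaryl diazomethyl ketones with alkoxy- and siloxyalkynes; what is new is the C2=C3 bond of a 4-pyranone as the vinyl unit, which should serve because it is a polarised enol-ether-type alkene with less aromatic stabilisation to give up than the benzene and furan rings that already take part. Ring A is closed by the disrotatory six-electron electrocyclisation that forms C4a–C5, the bonds C5–C6 and C7–C8 coming from the cycloaddition, and pyranone C3 is the only carbon terminus within reach of the ketene, so there is one mode of closure. No stereocentre is created in the product: the centres at cyclobutenone C4 and at C4a of 24 are transient and C* is a remote spectator. The step needs the CH terminus of the ynol ether to bond to the ketene carbonyl carbon, which the polarity of both partners secures and which places OMe on C7 and the former ketene oxygen as the chelated 5-OH; it also needs the ketene to prefer the alkyne over the side-chain styrene, secured by the electron-rich alkyne in excess, and light absorbed only by the diazo ketone, secured by the 405–450 nm window that lies outside the absorption of the E-styrene and the aryl pyranone.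

Step 15
Reactants: 25 5-hydroxy-7-methoxy-3-Ar*-4H-chromen-4-one
Product: 26 caraganin A, 3-{5-[(1R,2E)-1-(2,4-dimethoxyphenyl)-3-(4-hydroxyphenyl)prop-2-en-1-yl]-2,4-dihydroxyphenyl}-5-hydroxy-7-methoxy-4H-chromen-4-one
Conditions: ZnBr2 (4 equiv), n-PrSH (8 equiv), CH2Cl2, 0 °C to rt
Reagents that add atoms: none
Why: Lewis-acid-assisted thiolysis of the three aryl MOM acetals (the thiol captures the methoxymethyl unit as an O,S-acetal) works without protic acid, so the ortho-hydroxycinnamyl unit should not cyclise to a flavan, and the chelated 5-hydroxyl, the methyl ethers, the E-alkene and C* are untouched.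

**Compound list**

1 | 5-bromo-2,4-dihydroxybenzaldehyde | O=Cc1cc(Br)c(O)cc1O | starting material
2 | 5-bromo-2,4-bis(methoxymethoxy)benzaldehyde | O=Cc1cc(Br)c(OCOC)cc1OCOC | intermediate
3 | 4'-hydroxyacetophenone | CC(=O)c1ccc(O)cc1 | starting material
4 | 4'-(methoxymethoxy)acetophenone | CC(=O)c1ccc(OCOC)cc1 | intermediate
5 | (2E)-3-[5-bromo-2,4-bis(methoxymethoxy)phenyl]-1-[4-(methoxymethoxy)phenyl]prop-2-en-1-one | COCOc1ccc(C(=O)/C=C/c2cc(Br)c(OCOC)cc2OCOC)cc1 | intermediate
6 | 2,4-dimethoxyphenylboronic acid | COc1ccc(B(O)O)c(OC)c1 | starting material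
7 | (3S)-3-[5-bromo-2,4-bis(methoxymethoxy)phenyl]-3-(2,4-dimethoxyphenyl)-1-[4-(methoxymethoxy)phenyl]propan-1-one | COc1ccc([C@H](CC(=O)c2ccc(OCOC)cc2)c2cc(Br)c(OCOC)cc2OCOC)c(OC)c1 | intermediate
8 | (3S)-3-[5-bromo-2,4-bis(methoxymethoxy)phenyl]-3-(2,4-dimethoxyphenyl)-1-[4-(methoxymethoxy)phenyl]propan-1-ol, C1 epimers | COc1ccc([C@H](CC(O)c2ccc(OCOC)cc2)c2cc(Br)c(OCOC)cc2OCOC)c(OC)c1 | intermediate
9 | 1-bromo-5-[(1S,2E)-1-(2,4-dimethoxyphenyl)-3-[4-(methoxymethoxy)phenyl]prop-2-en-1-yl]-2,4-bis(methoxymethoxy)benzene | COc1ccc([C@H](/C=C/c2ccc(OCOC)cc2)c2cc(Br)c(OCOC)cc2OCOC)c(OC)c1 | intermediate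
10 | 2-Ar*-4,4,5,5-tetramethyl-1,3,2-dioxaborolane | COc1ccc([C@H](/C=C/c2ccc(OCOC)cc2)c2cc(B3OC(C)(C)C(C)(C)O3)c(OCOC)cc2OCOC)c(OC)c1 | intermediate
11 | comenic acid (5-hydroxy-4-oxo-4H-pyran-2-carboxylic acid) | O=C(O)c1cc(=O)c(O)co1 | starting material
12 | methyl 5-hydroxy-4-oxo-4H-pyran-2-carboxylate | COC(=O)c1cc(=O)c(O)co1 | intermediate
13 | methyl 4-oxo-5-[(trifluoromethanesulfonyl)oxy]-4H-pyran-2-carboxylate | COC(=O)c1cc(=O)c(OS(=O)(=O)C(F)(F)F)co1 | intermediate
14 | methyl 5-Ar*-4-oxo-4H-pyran-2-carboxylate | COc1ccc([C@H](/C=C/c2ccc(OCOC)cc2)c2cc(-c3coc(C(=O)OC)cc3=O)c(OCOC)cc2OCOC)c(OC)c1 | intermediate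
15 | 5-Ar*-4-oxo-4H-pyran-2-carboxylic acid | COc1ccc([C@H](/C=C/c2ccc(OCOC)cc2)c2cc(-c3coc(C(=O)O)cc3=O)c(OCOC)cc2OCOC)c(OC)c1 | intermediate
16 | 5-Ar*-4-oxo-4H-pyran-2-carbonyl chloride | COc1ccc([C@H](/C=C/c2ccc(OCOC)cc2)c2cc(-c3coc(C(Cl)=O)cc3=O)c(OCOC)cc2OCOC)c(OC)c1 | intermediate (not isolated)
17 | 2-(diazoacetyl)-5-Ar*-4H-pyran-4-one | COc1ccc([C@H](/C=C/c2ccc(OCOC)cc2)c2cc(-c3coc(C(=O)C=[N+]=[N-])cc3=O)c(OCOC)cc2OCOC)c(OC)c1 | intermediate
18 | 2-chloro-1,1-dimethoxyethane | COC(CCl)OC | starting material
19 | sodium methoxyacetylide | [Na+].[C-]#COC | intermediate (not isolated)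
20 | methoxyacetylene | C#COC | intermediate
21 | (5-Ar*-4-oxo-4H-pyran-2-yl)ketene | COc1ccc([C@H](/C=C/c2ccc(OCOC)cc2)c2cc(-c3coc(C=C=O)cc3=O)c(OCOC)cc2OCOC)c(OC)c1 | intermediate (not isolated)
22 | 3-methoxy-4-(5-Ar*-4-oxo-4H-pyran-2-yl)cyclobut-2-en-1-one, C4 epimers | COc1ccc([C@H](/C=C/c2ccc(OCOC)cc2)c2cc(-c3coc(C4C(OC)=CC4=O)cc3=O)c(OCOC)cc2OCOC)c(OC)c1 | intermediate (not isolated)
23 | 3-methoxy-4-(5-Ar*-4-oxo-4H-pyran-2-yl)buta-1,3-dien-1-one, pyranonyl cis to the ketene-bearing carbon | COc1ccc([C@H](/C=C/c2ccc(OCOC)cc2)c2cc(-c3coc(/C=C(\C=C=O)OC)cc3=O)c(OCOC)cc2OCOC)c(OC)c1 | intermediate (not isolated)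
24 | 7-methoxy-3-Ar*-4aH-chromene-4,5-dione (keto tautomer of 25) | COc1ccc([C@H](/C=C/c2ccc(OCOC)cc2)c2cc(C3=COC4=CC(OC)=CC(=O)C4C3=O)c(OCOC)cc2OCOC)c(OC)c1 | intermediate (not isolated)
25 | 5-hydroxy-7-methoxy-3-Ar*-4H-chromen-4-one | COc1ccc([C@H](/C=C/c2ccc(OCOC)cc2)c2cc(-c3coc4cc(OC)cc(O)c4c3=O)c(OCOC)cc2OCOC)c(OC)c1 | intermediate
26 | caraganin A | COc1ccc([C@H](/C=C/c2ccc(O)cc2)c2cc(-c3coc4cc(OC)cc(O)c4c3=O)c(O)cc2O)c(OC)c1 | target

**Step count and risks**

Total step count: 15. Longest linear sequence: 11 steps (1, 3, 4, 5, 6, 7, 10, 11, 12, 14, 15, from 5-bromo-2,4-dihydroxybenzaldehyde).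

Steps most likely to fail:

1. Step 14 (Proposed new method). The cascade may stall at the cyclobutenone if the six-electron closure onto the pyranone is slow. The ketene may be lost to dimerisation or to cycloaddition with the styrene. The excited aryl pyranone may sensitise E/Z isomerisation of the side chain. Fallback with known isoflavone chemistry, setting out from boronate 10: commercial 2',6'-dihydroxy-4'-methoxyacetophenone is condensed with N,N-dimethylformamide dimethyl acetal (PhMe, 90 °C) to the enaminone (2E)-1-(2,6-dihydroxy-4-methoxyphenyl)-3-(dimethylamino)prop-2-en-1-one F1. Iodine-mediated cyclisation (I2, pyridine, CHCl3, rt) gives 5-hydroxy-3-iodo-7-methoxy-4H-chromen-4-one F2. Suzuki coupling of 10 with F2 (Pd(PPh3)4, K2CO3, 1,4-dioxane/H2O, 80 °C) should deliver 25, where the route is rejoined before step 15. Ring A is then bought rather than built.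

2. Step 12. Diazomethane may add as a 1,3-dipole to the electron-poor pyranone double bonds, or the acid chloride may be hydrolysed before acylation. Fallback, setting out from acid 15 (through acid chloride 16 made as in step 12): acyl Negishi coupling with MeZnCl and Pd(PPh3)4 (THF, 0 °C) gives 2-acetyl-5-Ar*-4H-pyran-4-one F3. Its lithium enolate (LiN(SiMe3)2, THF, −78 °C) is trifluoroacetylated with 2,2,2-trifluoroethyl trifluoroacetate to 4,4,4-trifluoro-1-(5-Ar*-4-oxo-4H-pyran-2-yl)butane-1,3-dione F4. Detrifluoroacetylative diazo transfer (MsN3, Et3N, H2O, MeCN, rt) gives 17, and the route continues with step 14. No diazomethane is used.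

3. Step 4. With ortho-substituted partners the insertion may be slow, the electron-rich boronic acid may be lost to protodeboronation, and facial discrimination may be insufficient. Fallback by auxiliary control, setting out from aldehyde 2: Horner–Wadsworth–Emmons olefination with diethyl {2-oxo-2-[(4R)-2-oxo-4-phenyl-1,3-oxazolidin-3-yl]ethyl}phosphonate (LiCl, iPr2NEt, MeCN) gives (4R)-3-{(2E)-3-[5-bromo-2,4-bis(methoxymethoxy)phenyl]prop-2-enoyl}-4-phenyl-1,3-oxazolidin-2-one F5. Copper-mediated conjugate addition of 2,4-dimethoxyphenylmagnesium bromide (CuBr·SMe2, THF, −40 to −20 °C) should occur anti to the auxiliary phenyl group in the magnesium chelate and give (4R)-3-{(3S)-3-[5-bromo-2,4-bis(methoxymethoxy)phenyl]-3-(2,4-dimethoxyphenyl)propanoyl}-4-phenyl-1,3-oxazolidin-2-one F6. Aminolysis with Me(MeO)NH·HCl and AlMe3 (CH2Cl2, 0 °C to rt) gives (3S)-3-[5-bromo-2,4-bis(methoxymethoxy)phenyl]-3-(2,4-dimethoxyphenyl)-N-methoxy-N-methylpropanamide F7. Addition of 4-(methoxymethoxy)phenylmagnesium bromide (THF, 0 °C) returns to ketone 7, and the route continues with step 5.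

**Further compounds**

F1 | step 14 | (2E)-1-(2,6-dihydroxy-4-methoxyphenyl)-3-(dimethylamino)prop-2-en-1-one | COc1cc(O)c(C(=O)/C=C/N(C)C)c(O)c1
F2 | step 14 | 5-hydroxy-3-iodo-7-methoxy-4H-chromen-4-one | COc1cc(O)c2c(=O)c(I)coc2c1
F3 | step 12 | 2-acetyl-5-Ar*-4H-pyran-4-one | COc1ccc([C@H](/C=C/c2ccc(OCOC)cc2)c2cc(-c3coc(C(C)=O)cc3=O)c(OCOC)cc2OCOC)c(OC)c1
F4 | step 12 | 4,4,4-trifluoro-1-(5-Ar*-4-oxo-4H-pyran-2-yl)butane-1,3-dione | COc1ccc([C@H](/C=C/c2ccc(OCOC)cc2)c2cc(-c3coc(C(=O)CC(=O)C(F)(F)F)cc3=O)c(OCOC)cc2OCOC)c(OC)c1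
F5 | step 4 | (4R)-3-{(2E)-3-[5-bromo-2,4-bis(methoxymethoxy)phenyl]prop-2-enoyl}-4-phenyl-1,3-oxazolidin-2-one | O=C(/C=C/c1cc(Br)c(OCOC)cc1OCOC)N1C(=O)OC[C@H]1c1ccccc1
F6 | step 4 | (4R)-3-{(3S)-3-[5-bromo-2,4-bis(methoxymethoxy)phenyl]-3-(2,4-dimethoxyphenyl)propanoyl}-4-phenyl-1,3-oxazolidin-2-one | COc1ccc([C@H](CC(=O)N2C(=O)OC[C@H]2c2ccccc2)c2cc(Br)c(OCOC)cc2OCOC)c(OC)c1
F7 | step 4 | (3S)-3-[5-bromo-2,4-bis(methoxymethoxy)phenyl]-3-(2,4-dimethoxyphenyl)-N-methoxy-N-methylpropanamide | COc1ccc([C@H](CC(=O)N(C)OC)c2cc(Br)c(OCOC)cc2OCOC)c(OC)c1
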